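## Analysis of the target

The target 23 is a 1,2-dioxane (ring atoms O1, O2, C3, C4, C5, C6). It carries a methyl acetate arm (C2, C1) at C3, a methyl group at C4, and at C6 both a methyl group and a (2E,4E)-2,4-dimethyl-6-phenylhexa-2,4-dienyl chain (C7 to C12, then phenyl). The stereocentres are C3 (S), C4 (R) and the fully substituted peroxy carbon C6 (R). The C3 arm and the C4 methyl group are trans, and the C6 methyl group is cis to the C3 arm and trans to the C4 methyl group, so in the chair every substituent is equatorial except the C6 methyl group, which is axial. C3 is a β-peroxy ester carbon that reversible oxa-Michael addition can correct, and C4 is an ordinary methyl-bearing centre, so the hard centre is C6. C6 bears CH3 and CH2R, two groups of almost equal size, has no neighbouring functional group and cannot be made by SN2 at a tertiary C–OO bond, so neither equilibration nor a chair-like ring closure can tell its two carbon groups apart. The feature the route exploits is the axial C6–CH3 bond on the ring carbon next to O1, which is the bond an axial attack on a ring cation at C6 would form. The O–O bond (hydrides, low-valent metals, radicals), the β-peroxy ester (strong base) and the trisubstituted 1,3-diene (ozone, acid, electrophiles) are sensitive, so the diene must arrive late and under neutral conditions.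

## Retrosynthetic reasoning

**C9–C10.** The diene of 23 is cut between its two alkenes into bromoalkene 17 and alkenylzinc 22, which comes from alkyne 20 through 21. Both alkene geometries are then fixed in the fragments, the union is neutral, and the ozone- and cation-sensitive diene stays out of all earlier steps. The forward coupling must retain both geometries and leave the O–O bond alone.

**C6–CH3 (key disconnection).** The axial methyl group of 17 is removed to give peroxyketal 15 and its ring cation 16. A nucleophile that attacks a six-membered ring cation at C6 enters axially and ends trans to the C4 methyl group. In the target that position is held by the methyl group, not the chain, so the chain stub must already sit on C6 and the methyl group must be the incoming group. The forward step must ionize only the exocyclic C6–O bond and transfer methyl faster than the cation loses a proton. Both C6 epimers of 15 converge on 16.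

**O2–C3.** Ring 15 is opened at the O2–C3 bond to hydroperoxy ketal 14. Forward, a 6-exo oxa-Michael addition closes the ring and sets C3 trans to C4. This bond is chosen because its centre C3 stays correctable by retro-addition.

**Both C6–O bonds.** The two C–O bonds at C6 of 14 are traced to the 1,1-disubstituted alkene of 12. Ozonolysis with capture of carbonyl oxide 13 by the alcohol solvent installs the O–O unit and the ketal oxidation level in one step without a free ketone. The enoate and the bromoalkene must survive as the electron-poor alkenes.

**C2=C3 and the bromoalkene.** Enoate 12 is cut at C2=C3 into ylide 10 and aldehyde 11, made from alcohol 9. The bromoalkene of 9 comes from the terminal alkyne of 7 by syn carbometalation through 8, which fixes the C8 methyl group and the (E) geometry before any peroxide is present.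

**C4–C5 and the C4 stereocentre.** Alcohol 7 comes from imide 6. The C4–C5 bond of 6 is formed by auxiliary-controlled alkylation of 4, through enolate 5, with allylic bromide 3. Bromide 3 is made from the symmetric dibromide 1 and alkynyl Grignard 2. This sets C4, the only stereocentre that is not made under control of the ring.

**Chain alkyne.** Alkyne 20 is cut at its propargylic C–C bond into 18 and 19.

## Alternatives that were turned down

**Alternative 1:** the textbook route. The C6–O1 bond is disconnected to a 2-methylalkene and the O2–C3 bond to an enoate. Forward, Mukaiyama–Isayama peroxidation (cobalt catalyst, O2, Et3SiH) gives the tertiary silyl peroxide A1, and desilylation with oxa-Michael closure gives the ring. It is short, but the C6 radical is acyclic and far from C4, so O2 is captured on both faces and both C6 epimers form. The hardest stereocentre is then set only by chromatography, and half the material is lost late. With the full chain present the diene would also compete for hydrogen atom transfer.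

**Alternative 2:** convergent Hosomi–Sakurai union at C6–C7. The peroxycarbenium ion from the methyl-bearing peroxyketal A2 would be trapped by the α-silyl diene A3. This joins two fragments of similar size at the quaternary carbon and is the shortest route on paper. It fails on stereochemistry: in the half-chair cation the incoming group goes axial, trans to the C4 methyl group, so the chain ends axial and the methyl equatorial. The product is the C6 epimer A4, not 23. The same analysis shows that only the methyl group may be the incoming group, which is the route adopted. A3 would also cost several steps of its own.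

**Alternative 3:** [4+2] cycloaddition of singlet oxygen. Both C–O bonds are disconnected to the 3,5-diene A5, giving the 3,6-dihydro-1,2-dioxine A6, followed by diimide reduction of C4=C5. The diene terminus C6 is disubstituted, so the s-cis conformer is strained and the ene reaction with the many allylic hydrogens should dominate. The side-chain diene competes as well. The product is racemic, and the reduction would have to set C4 on a ring whose two faces are not clearly different. It offers no control of absolute configuration.

Key step: step 8

Remark on the chemistry: the ketal carbon C6 of 14 and 15 is carried as a mixture of both configurations, which is harmless because step 8 passes through the planar ion 16.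

## Route

Step 1
Reactants: 1 3-bromo-2-(bromomethyl)prop-1-ene; 2 ethynylmagnesium bromide
Product: 3 2-(bromomethyl)pent-1-en-4-yne
Conditions: 2 (1 equiv) added to 1 (3 equiv), CuBr·SMe2 (5 mol%), THF, −20 to 0 °C
Reagents that add atoms: none
Why: Copper-catalysed substitution of an allylic bromide by an alkynyl Grignard reagent (skipped-enyne synthesis); 1 is symmetric, so direct and SN2' attack give the same product, and the excess of 1 should suppress a second substitution.

Step 2
Reactants: 4 (S)-4-benzyl-3-propionyloxazolidin-2-one; 3 2-(bromomethyl)pent-1-en-4-yne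
Product: 6 (S)-4-benzyl-3-[(R)-2-methyl-4-methylidenehept-6-ynoyl]oxazolidin-2-one, via sodium enolate 5 (not isolated)
Conditions: NaN(SiMe3)2, THF, −78 °C; then 3, −78 to −40 °C
Reagents that add atoms: none
Why: Evans asymmetric alkylation: the chelated (Z)-enolate 5 should be alkylated on the face opposite the benzyl group of the auxiliary, which sets the future C4 as (R); the allylic bromide is reactive enough at low temperature and the alkyne C–H is not acidic enough to quench the enolate.

Step 3
Reactants: 6 (S)-4-benzyl-3-[(R)-2-methyl-4-methylidenehept-6-ynoyl]oxazolidin-2-one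
Product: 7 (R)-2-methyl-4-methylidenehept-6-yn-1-ol
Conditions: LiBH4, MeOH (1 equiv), Et2O, 0 °C
Reagents that add atoms: none
Why: Reductive removal of the oxazolidinone auxiliary with LiBH4 should give the primary alcohol without touching the stereocentre, the alkene or the alkyne.

Step 4
Reactants: 7 (R)-2-methyl-4-methylidenehept-6-yn-1-ol
Product: 9 (2R,6E)-7-bromo-2,6-dimethyl-4-methylidenehept-6-en-1-ol, via alkenylalane 8 (not isolated)
Conditions: AlMe3 (3 equiv), Cp2ZrCl2 (0.3 equiv), CH2Cl2, 0 °C to rt; then N-bromosuccinimide, THF, −30 to 0 °C
Reagents that add atoms: trimethylaluminium C[Al](C)C; N-bromosuccinimide O=C1CCC(=O)N1Br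
Why: Negishi carboalumination adds methyl and aluminium syn across the terminal alkyne with aluminium at the terminus, and brominolysis of 8 with retention should give the (E)-bromoalkene; the alcohol is carried as its aluminium alkoxide and the 1,1-disubstituted alkene should not react.

Step 5
Reactants: 9 (2R,6E)-7-bromo-2,6-dimethyl-4-methylidenehept-6-en-1-ol; 10 methyl (triphenylphosphoranylidene)acetate
Product: 12 methyl (2E,4R,8E)-9-bromo-4,8-dimethyl-6-methylidenenona-2,8-dienoate, via aldehyde 11 (not isolated)
Conditions: Dess–Martin periodinane, NaHCO3, CH2Cl2, 0 °C to rt; then 10, rt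
Reagents that add atoms: none
Why: Dess–Martin oxidation followed in the same flask by a Wittig reaction with the stabilised ylide should give the (E)-enoate; trapping aldehyde 11 without isolation limits epimerisation of the α-stereocentre.

Step 6
Reactants: 12 methyl (2E,4R,8E)-9-bromo-4,8-dimethyl-6-methylidenenona-2,8-dienoate
Product: 14 methyl (2E,4R,6RS,8E)-9-bromo-6-hydroperoxy-6-methoxy-4,8-dimethylnona-2,8-dienoate, via carbonyl oxide 13 (not isolated)
Conditions: O3, CH2Cl2/MeOH 1:1, Sudan Red 7B as end-point indicator, −78 °C; argon purge, no reductive work-up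
Reagents that add atoms: ozone [O-][O+]=O; methanol CO
Why: Ozone should attack the electron-rich 1,1-disubstituted alkene well before the deactivated enoate and bromoalkene; the primary ozonide should fragment to formaldehyde and the more substituted carbonyl oxide 13, which methanol captures as the α-methoxy hydroperoxide (Criegee mechanism with alcohol trapping).

Step 7
Reactants: 14 methyl (2E,4R,6RS,8E)-9-bromo-6-hydroperoxy-6-methoxy-4,8-dimethylnona-2,8-dienoate
Product: 15 methyl 2-[(3S,4R,6RS)-6-[(E)-3-bromo-2-methylprop-2-en-1-yl]-6-methoxy-4-methyl-1,2-dioxan-3-yl]acetate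
Conditions: Et2NH (0.3 equiv), CF3CH2OH, rt
Reagents that add atoms: none
Why: Amine-mediated intramolecular oxa-Michael addition of the hydroperoxide to the (E)-enoate (6-exo-trig) closes the 1,2-dioxane; a chair-like transition state with the C4 methyl group and the acceptor arm equatorial should give the 3,4-trans (3S) isomer, which is also the more stable one.

Step 8
Reactants: 15 methyl 2-[(3S,4R,6RS)-6-[(E)-3-bromo-2-methylprop-2-en-1-yl]-6-methoxy-4-methyl-1,2-dioxan-3-yl]acetate
Product: 17 methyl 2-[(3S,4R,6R)-6-[(E)-3-bromo-2-methylprop-2-en-1-yl]-4,6-dimethyl-1,2-dioxan-3-yl]acetate, via peroxycarbenium ion 16 (not isolated)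
Conditions: Me2TiCl2 (2 equiv, made from Me2Zn and TiCl4 in CH2Cl2 at −30 °C), CH2Cl2, −78 to −40 °C; aqueous NaHCO3 quench
Reagents that add atoms: dimethylzinc C[Zn]C (delivers the methyl group through Me2TiCl2, C[Ti](C)(Cl)Cl)
Why: Proposed new method: Me2TiCl2 should complex the exocyclic methoxy group of 15 and ionize the C6–OMe bond to the cyclic peroxycarbenium ion 16, which a methyl–titanium bond then quenches at C6; the closest known reaction types are the Lewis-acid-mediated substitution of cyclic alkoxy peroxides by allylsilanes and silyl enol ethers through peroxycarbenium ions, the methylation of ketals and tertiary ethers by methyltitanium chlorides, and the axial C-methylation of tetrahydropyranyl oxocarbenium ions by AlMe3. No ring is closed; the step forms the C6–CH3 bond and the only new stereocentre is C6. Ion 16 should adopt the half-chair in which the C3 acetate arm and the C4 methyl group are both pseudo-equatorial, and attack along the pseudo-axial trajectory that leads directly to a chair places the incoming methyl group axial, trans to the C4 methyl group and cis to the C3 arm, with the bromoalkenyl arm left equatorial, which is the (6R) configuration. Attack on the other half-chair would force the incoming methyl group into a syn-axial clash with the C4 methyl group, so it is the C4 stereocentre that secures the facial selectivity. Both C6 epimers of 15 give the same ion 16, so the step is stereoconvergent. Beyond facial selectivity the step needs ionization of the exocyclic C–OMe bond in preference to the ring C6–O1 bond and methyl transfer faster than proton loss from C5 or C7; the low temperature, the non-basic reagent and the preference of tetravalent titanium chlorides for peroxycarbenium formation from methoxy peroxyketals argue for both. The ester, the bromoalkene and the O–O bond should be inert to the weakly nucleophilic methyltitanium species at −78 °C.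

Step 9
Reactants: 18 benzyl bromide; 19 prop-1-yn-1-ylmagnesium bromide
Product: 20 but-2-yn-1-ylbenzene
Conditions: CuBr·SMe2 (5 mol%), THF, 0 to 50 °C
Reagents that add atoms: none
Why: Copper-catalysed coupling of an alkynyl Grignard reagent with a benzylic bromide should give the internal alkyne directly.

Step 10
Reactants: 17 methyl 2-[(3S,4R,6R)-6-[(E)-3-bromo-2-methylprop-2-en-1-yl]-4,6-dimethyl-1,2-dioxan-3-yl]acetate; 20 but-2-yn-1-ylbenzene
Product: 23 methyl 2-[(3S,4R,6R)-4,6-dimethyl-6-[(2E,4E)-2,4-dimethyl-6-phenylhexa-2,4-dien-1-yl]-1,2-dioxan-3-yl]acetate, via alkenylzirconocene chloride 21 (not isolated), via alkenylzinc chloride 22 (not isolated)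
Conditions: 20 (2.0 equiv), Cp2Zr(H)Cl (2.2 equiv), THF, rt to 40 °C, then 20 (0.4 equiv) to consume residual hydride; ZnCl2, 0 °C; then 17, Pd(PPh3)4 (5 mol%), THF, rt
Reagents that add atoms: none
Why: Hydrozirconation is a syn addition that, after equilibration, should place zirconium on the less hindered, methyl-bearing carbon; transmetalation to zinc and Negishi coupling with the bromoalkene under zerovalent palladium catalysis proceed with retention at both alkenes and should give the (2E,4E)-diene. The neutral conditions avoid retro-oxa-Michael opening of the β-peroxy ester, and hindered dialkyl peroxides should tolerate palladium-catalysed cross-coupling.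

## Compound list

1 | 3-bromo-2-(bromomethyl)prop-1-ene | C=C(CBr)CBr | starting material
2 | ethynylmagnesium bromide | C#C[Mg]Br | starting material
3 | 2-(bromomethyl)pent-1-en-4-yne | C=C(CBr)CC#C | intermediate
4 | (S)-4-benzyl-3-propionyloxazolidin-2-one | CCC(=O)N1[C@@H](Cc2ccccc2)COC1=O | starting material
5 | sodium (Z)-1-[(S)-4-benzyl-2-oxooxazolidin-3-yl]prop-1-en-1-olate | C/C=C(\[O-])N1[C@@H](Cc2ccccc2)COC1=O.[Na+] | intermediate
6 | (S)-4-benzyl-3-[(R)-2-methyl-4-methylidenehept-6-ynoyl]oxazolidin-2-one | C#CCC(=C)C[C@@H](C)C(=O)N1[C@@H](Cc2ccccc2)COC1=O | intermediate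
7 | (R)-2-methyl-4-methylidenehept-6-yn-1-ol | C#CCC(=C)C[C@@H](C)CO | intermediate
8 | [(1E,6R)-7-(dimethylalumanyloxy)-2,6-dimethyl-4-methylidenehept-1-en-1-yl]dimethylalumane | C[Al](C)OC[C@H](C)CC(=C)C/C(C)=C/[Al](C)C | intermediate
9 | (2R,6E)-7-bromo-2,6-dimethyl-4-methylidenehept-6-en-1-ol | OC[C@H](C)CC(=C)C/C(C)=C/Br | intermediate
10 | methyl (triphenylphosphoranylidene)acetate | COC(=O)C=P(c1ccccc1)(c1ccccc1)c1ccccc1 | starting material
11 | (2R,6E)-7-bromo-2,6-dimethyl-4-methylidenehept-6-enal | O=C[C@H](C)CC(=C)C/C(C)=C/Br | intermediate
12 | methyl (2E,4R,8E)-9-bromo-4,8-dimethyl-6-methylidenenona-2,8-dienoate | COC(=O)/C=C/[C@H](C)CC(=C)C/C(C)=C/Br | intermediate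
13 | methyl (2E,4R,8E)-9-bromo-4,8-dimethyl-6-oxonona-2,8-dienoate O-oxide (carbonyl oxide) | COC(=O)/C=C/[C@H](C)CC(=[O+][O-])C/C(C)=C/Br | intermediate
14 | methyl (2E,4R,6RS,8E)-9-bromo-6-hydroperoxy-6-methoxy-4,8-dimethylnona-2,8-dienoate | COC(=O)/C=C/[C@H](C)CC(OC)(OO)C/C(C)=C/Br | intermediate
15 | methyl 2-[(3S,4R,6RS)-6-[(E)-3-bromo-2-methylprop-2-en-1-yl]-6-methoxy-4-methyl-1,2-dioxan-3-yl]acetate | COC(=O)C[C@@H]1OOC(OC)(C/C(C)=C/Br)C[C@H]1C | intermediate
16 | (3S,4R)-6-[(E)-3-bromo-2-methylprop-2-en-1-yl]-3-(2-methoxy-2-oxoethyl)-4-methyl-4,5-dihydro-3H-1,2-dioxin-1-ium | COC(=O)C[C@@H]1O[O+]=C(C/C(C)=C/Br)C[C@H]1C | intermediate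
17 | methyl 2-[(3S,4R,6R)-6-[(E)-3-bromo-2-methylprop-2-en-1-yl]-4,6-dimethyl-1,2-dioxan-3-yl]acetate | COC(=O)C[C@@H]1OO[C@@](C)(C/C(C)=C/Br)C[C@H]1C | intermediate
18 | benzyl bromide | BrCc1ccccc1 | starting material
19 | prop-1-yn-1-ylmagnesium bromide | CC#C[Mg]Br | starting material
20 | but-2-yn-1-ylbenzene | CC#CCc1ccccc1 | intermediate
21 | chlorobis(cyclopentadienyl)[(E)-4-phenylbut-2-en-2-yl]zirconium | C/C(=C\Cc1ccccc1)[Zr](Cl)(C1C=CC=C1)C1C=CC=C1 | intermediate
22 | [(E)-4-phenylbut-2-en-2-yl]zinc chloride | C/C(=C\Cc1ccccc1)[Zn]Cl | intermediate
23 | methyl 2-[(3S,4R,6R)-4,6-dimethyl-6-[(2E,4E)-2,4-dimethyl-6-phenylhexa-2,4-dien-1-yl]-1,2-dioxan-3-yl]acetate | COC(=O)C[C@@H]1OO[C@@](C)(C/C(C)=C/C(C)=C/Cc2ccccc2)C[C@H]1C | target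

## Step count and least certain steps

Total step count: 10. Longest linear sequence: 9 (steps 1 to 8 and step 10).

**Step 8 (key step, proposed new method).** The most likely failures are ionization of the ring C6–O1 bond instead of the exocyclic C6–OMe bond (ring opening), proton loss from the cation to a peroxy enol ether, or attack of the methyl–metal species on the O–O bond. Neither the ionization regiochemistry nor methyl transfer to a peroxycarbenium ion has a direct model. The fallback uses known chemistry, sets out from 12 and returns at 17. Mukaiyama–Isayama peroxidation of the 1,1-disubstituted alkene (Co(thd)2, thd = 2,2,6,6-tetramethylheptane-3,5-dionate, divalent cobalt; O2; Et3SiH) should give methyl (2E,4R,6RS,8E)-9-bromo-4,6,8-trimethyl-6-[(triethylsilyl)peroxy]nona-2,8-dienoate F1. Desilylation (HCl cat., MeOH) and oxa-Michael closure (Et2NH, CF3CH2OH) should then give 17 together with its C6 epimer methyl 2-[(3S,4R,6S)-6-[(E)-3-bromo-2-methylprop-2-en-1-yl]-4,6-dimethyl-1,2-dioxan-3-yl]acetate F2, to be separated by chromatography. This gives up the control at C6.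

**Step 7.** The ring closure may show poor facial selectivity at C3, or slow closure may let base-induced degradation of the hydroperoxide compete, because the acceptor is only a simple enoate. The fallback replaces kinetic control by late equilibration; it sets out from 14 and returns at 17. Any 3,4-cis isomer, methyl 2-[(3R,4R,6RS)-6-[(E)-3-bromo-2-methylprop-2-en-1-yl]-6-methoxy-4-methyl-1,2-dioxan-3-yl]acetate F3, is carried through the methylation of step 8, where C4 alone should still direct the methyl group trans. This gives methyl 2-[(3R,4R,6R)-6-[(E)-3-bromo-2-methylprop-2-en-1-yl]-4,6-dimethyl-1,2-dioxan-3-yl]acetate F4. Base-mediated retro-oxa-Michael and re-addition (DBU, CF3CH2OH) should then convert F4 into the all-equatorial C3 arrangement of 17.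

**Step 6.** Ozone may over-oxidize the bromoalkene or enoate, or the primary ozonide may fragment the other way (ketone plus formaldehyde oxide), which loses the methoxy hydroperoxide. The fallback sets out from 12 and returns at 14. Lemieux–Johnson cleavage (OsO4 cat., NaIO4, 2,6-lutidine, dioxane/H2O) should give methyl (2E,4R,8E)-9-bromo-4,8-dimethyl-6-oxonona-2,8-dienoate F5. Acid-catalysed hydroperoxyketalization (ethereal H2O2, MeOH, camphorsulfonic acid cat.) would then give 14.

**Step 10.** Regiocontrol in the hydrozirconation of the unsymmetrical alkyne may be incomplete, and residual zirconium hydride or low-valent metal may reduce the O–O bond. The fallback sets out from 20 and returns at 22. Hydrozirconation followed by iodinolysis (Cp2Zr(H)Cl, then I2) gives the isolable (E)-(3-iodobut-2-en-1-yl)benzene F6, which is purified from its regioisomer. Iodine–lithium exchange (t-BuLi, Et2O, −78 °C) and ZnCl2 then give a hydride-free solution of 22 for the same coupling with 17.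

## Further compounds

F1 | step 8 | methyl (2E,4R,6RS,8E)-9-bromo-4,6,8-trimethyl-6-[(triethylsilyl)peroxy]nona-2,8-dienoate | COC(=O)/C=C/[C@H](C)CC(C)(OO[Si](CC)(CC)CC)C/C(C)=C/Br
F2 | step 8 | methyl 2-[(3S,4R,6S)-6-[(E)-3-bromo-2-methylprop-2-en-1-yl]-4,6-dimethyl-1,2-dioxan-3-yl]acetate | COC(=O)C[C@@H]1OO[C@](C)(C/C(C)=C/Br)C[C@H]1C
F3 | step 7 | methyl 2-[(3R,4R,6RS)-6-[(E)-3-bromo-2-methylprop-2-en-1-yl]-6-methoxy-4-methyl-1,2-dioxan-3-yl]acetate | COC(=O)C[C@H]1OOC(OC)(C/C(C)=C/Br)C[C@H]1C
F4 | step 7 | methyl 2-[(3R,4R,6R)-6-[(E)-3-bromo-2-methylprop-2-en-1-yl]-4,6-dimethyl-1,2-dioxan-3-yl]acetate | COC(=O)C[C@H]1OO[C@@](C)(C/C(C)=C/Br)C[C@H]1C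
F5 | step 6 | methyl (2E,4R,8E)-9-bromo-4,8-dimethyl-6-oxonona-2,8-dienoate | COC(=O)/C=C/[C@H](C)CC(=O)C/C(C)=C/Br
F6 | step 10 | (E)-(3-iodobut-2-en-1-yl)benzene | I/C(C)=C/Cc1ccccc1
A1 | alternative 1 | methyl (2E,4R,6RS,8E,10E)-4,6,8,10-tetramethyl-12-phenyl-6-[(triethylsilyl)peroxy]dodeca-2,8,10-trienoate | COC(=O)/C=C/[C@H](C)CC(C)(OO[Si](CC)(CC)CC)C/C(C)=C/C(C)=C/Cc1ccccc1
A2 | alternative 2 | methyl 2-[(3S,4R,6RS)-6-methoxy-4,6-dimethyl-1,2-dioxan-3-yl]acetate | COC(=O)C[C@@H]1OOC(C)(OC)C[C@H]1C
A3 | alternative 2 | trimethyl[(4E)-2,4-dimethyl-6-phenylhexa-1,4-dien-3-yl]silane | C=C(C)C([Si](C)(C)C)/C(C)=C/Cc1ccccc1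
A4 | alternative 2 | methyl 2-[(3S,4R,6S)-4,6-dimethyl-6-[(2E,4E)-2,4-dimethyl-6-phenylhexa-2,4-dien-1-yl]-1,2-dioxan-3-yl]acetate | COC(=O)C[C@@H]1OO[C@](C)(C/C(C)=C/C(C)=C/Cc2ccccc2)C[C@H]1C
A5 | alternative 3 | methyl (3E,5E,8E,10E)-4,6,8,10-tetramethyl-12-phenyldodeca-3,5,8,10-tetraenoate | COC(=O)C/C=C(C)/C=C(C)/C/C(C)=C/C(C)=C/Cc1ccccc1
A6 | alternative 3 | methyl 2-[6-[(2E,4E)-2,4-dimethyl-6-phenylhexa-2,4-dien-1-yl]-4,6-dimethyl-3,6-dihydro-1,2-dioxin-3-yl]acetate | COC(=O)CC1OOC(C)(C/C(C)=C/C(C)=C/Cc2ccccc2)C=C1C
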